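## Retrosynthetic overview

1. The last bond is C7'=C8'. It is made by a Wittig reaction between a C15 dienyl phosphonium salt (acyclic end, C1'–C7') and a C35 apo-8'-carotenal (ring end plus C7–C8').
2. The C35 aldehyde comes from a C6–C7 Suzuki–Miyaura coupling of a cyclohexenyl triflate with an octaenyl boronate. The boronate is made by one-sided boryl-olefination of the symmetric C20 crocetin dialdehyde.
3. Key step (ring end): ortho C-methylation of 2,6-xylenol destroys its aromaticity and its mirror symmetry in one operation and gives 2,6,6-trimethylcyclohexa-2,4-dienone. A catalytic asymmetric 1,6-prenylation then sets C2, followed by reductive triflation and allylic hydroxylation.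
4. Acyclic end: one-sided Shi epoxidation of symmetric 2,6-dimethylhepta-2,5-diene sets C2'. SN2 opening with the C6 enynol and trans-reduction of the alkyne follow.
5. Ring order: there is one ring only, and no cyclisation closes it. It is the carbocycle of the arene, carried through the route.

Carotenoid numbering is used: ring end unprimed, acyclic end primed.

Assumption: prenyl pinacolboronate, prenyl bromide, 2-methylprop-1-enylmagnesium bromide, (E)-3-methylpent-2-en-4-yn-1-ol and crocetin dialdehyde are bought, and the ligand antipode used in step 2 is the one that a test run shows to give the (5S)-enone.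

## Route

**Step 1**
Reactants: 1 2,6-dimethylphenol
Product: 3 2,6,6-trimethylcyclohexa-2,4-dien-1-one, via lithium 2,6-dimethylphenoxide 2 (not isolated)
Conditions: n-BuLi (1.0 equiv), toluene, 0 °C to rt; MeI (4 equiv), sealed vessel, 140 °C, 3 h; wash with KOH/MeOH/H2O, distil, keep at −20 °C
Reagents that add atoms: methyl iodide, CI
Why: Alkylative dearomatisation (C-alkylation of an ambident phenoxide) works here because the aggregated lithium phenoxide in toluene has its oxygen shielded, so soft MeI is attacked by the ortho carbon and the new quaternary carbon forbids re-aromatisation; the modest yield is bought with very cheap material, the product already carries the gem-dimethyl carbon, the ring methyl and the C6 oxygen handle, and no stereocentre is formed.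

**Step 2**
Reactants: 3 2,6,6-trimethylcyclohexa-2,4-dien-1-one; 4 4,4,5,5-tetramethyl-2-(3-methylbut-2-en-1-yl)-1,3,2-dioxaborolane (prenyl pinacolboronate)
Product: 6 (5S)-2,6,6-trimethyl-5-(3-methylbut-2-en-1-yl)cyclohex-2-en-1-one, via deconjugated cyclohex-3-enone isomer 5 (not isolated)
Conditions: CuCl (5 mol %), chiral sulfonate-bearing 4,5-diphenylimidazolinium salt (NHC precursor, 5.5 mol %), NaOt-Bu (20 mol %), 4 (1.5 equiv), MeOH (2 equiv), THF, 22 °C, 16 h; then DBU (0.2 equiv), CH2Cl2, rt
Reagents that add atoms: none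
Why: Proposed new method: the NHC-bound prenylcopper species formed from 4 by boron-to-copper exchange cannot reach the carbonyl of 3, which is walled in by the quaternary carbon and the 2-methyl group, so it binds the distal C4=C5 alkene, passes through a trivalent σ-allyl copper intermediate at C5 and reductively eliminates through its unhindered CH2 terminus (a bond between the CMe2 end and the neopentyl ring carbon is sterically excluded), with the chiral NHC choosing the ring face and so setting C5 as S (the later 2R centre), MeOH turning the catalyst over and DBU moving the alkene into conjugation; the closest known reaction types are the NHC–copper-catalysed enantioselective 1,6-conjugate addition of allyl and propargyl boron reagents to dienoates and the copper-catalysed asymmetric 1,6-addition of dialkylzincs to cyclic dienones.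

**Step 3**
Reactants: 6 (5S)-2,6,6-trimethyl-5-(3-methylbut-2-en-1-yl)cyclohex-2-en-1-one
Product: 8 (5R)-2,6,6-trimethyl-5-(3-methylbut-2-en-1-yl)cyclohex-1-en-1-yl trifluoromethanesulfonate, via lithium enolate 7 (not isolated)
Conditions: LiBH(s-Bu)3 (1.05 equiv), THF, −78 °C, 1 h; PhNTf2 (1.2 equiv), −78 °C to rt
Reagents that add atoms: N-phenylbis(trifluoromethanesulfonimide), O=S(=O)(N(c1ccccc1)S(=O)(=O)C(F)(F)F)C(F)(F)F
Why: In this conjugate hydride reduction with regiospecific enolate trapping, the bulky borohydride attacks the unsubstituted β-carbon of the hindered enone and O-triflation of the only possible enolate fixes the tetrasubstituted C5=C6 alkene, while the stereocentre is untouched (the descriptor turns to R only because the CIP ranks change).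

**Step 4**
Reactants: 8 (5R)-2,6,6-trimethyl-5-(3-methylbut-2-en-1-yl)cyclohex-1-en-1-yl trifluoromethanesulfonate
Product: 9 (5R)-5-[(2E)-4-hydroxy-3-methylbut-2-en-1-yl]-2,6,6-trimethylcyclohex-1-en-1-yl trifluoromethanesulfonate
Conditions: SeO2 (0.3 equiv), t-BuOOH (2.5 equiv), salicylic acid (0.1 equiv), CH2Cl2, 0 °C to rt, stopped at about 70 % conversion
Reagents that add atoms: tert-butyl hydroperoxide, CC(C)(C)OO (terminal oxidant); selenium dioxide, O=[Se]=O (oxygen carrier)
Why: Selenium dioxide allylic oxidation (ene reaction followed by a [2,3]-sigmatropic shift) hydroxylates only the E-methyl group of a trisubstituted gem-dimethyl alkene, and the electron-poor enol triflate alkene does not take part.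

**Step 5**
Reactants: 10 1-bromo-3-methylbut-2-ene (prenyl bromide); 11 2-methylprop-1-enylmagnesium bromide
Product: 12 2,6-dimethylhepta-2,5-diene
Conditions: CuI (5 mol %), THF, −20 °C to rt; distil
Reagents that add atoms: none
Why: In this copper-catalysed Grignard–allyl halide cross-coupling the alkenyl group is delivered to the primary (α) carbon of prenyl bromide because the γ-carbon is fully substituted, which gives the symmetric skipped diene.

**Step 6**
Reactants: 12 2,6-dimethylhepta-2,5-diene
Product: 13 (3S)-2,2-dimethyl-3-(3-methylbut-2-en-1-yl)oxirane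
Conditions: ent-Shi ketone (1,2:4,5-di-O-isopropylidene-β-L-erythro-2,3-hexodiulo-2,6-pyranose, 30 mol %), KHSO5 (as 2KHSO5·KHSO4·K2SO4, 0.7 equiv), K2CO3, Na2B4O7 buffer pH 10.5, Bu4NHSO4 (cat.), MeCN/CH2(OMe)2/H2O, 0 °C, 2 h; recover 12
Reagents that add atoms: potassium peroxymonosulfate, [K+].[O-]S(=O)(=O)OO
Why: In this Shi asymmetric epoxidation the chiral dioxirane attacks one of the two equivalent trisubstituted alkenes through the spiro transition state; the D-fructose-derived ketone gives R epoxides of RCH2CH=CMe2 alkenes, so its antipode sets the S centre (later C2'), and the shortfall of oxidant holds back the bis-epoxide.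

**Step 7**
Reactants: 13 (3S)-2,2-dimethyl-3-(3-methylbut-2-en-1-yl)oxirane; 14 (E)-3-methylpent-2-en-4-yn-1-ol
Product: 16 (2E,6S)-6-(2-hydroxypropan-2-yl)-3,9-dimethyldeca-2,8-dien-4-yn-1-ol, via dilithio enynol dianion 15 (not isolated)
Conditions: 14 (1.5 equiv), n-BuLi (3.0 equiv), THF, −78 to 0 °C; DMPU (20 vol %), 13 (1.0 equiv), 0 to 55 °C, 24 h; H2O
Reagents that add atoms: none
Why: In this SN2 epoxide opening the carbon end of the alkynol dianion is the reactive nucleophile; without a Lewis acid it attacks the less substituted oxirane carbon with clean inversion, and because the CIP ranks change at the same time the S epoxide gives the S carbinol with the configuration of the target at C2'.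

**Step 8**
Reactants: 16 (2E,6S)-6-(2-hydroxypropan-2-yl)-3,9-dimethyldeca-2,8-dien-4-yn-1-ol
Product: 18 (2E,4E,6S)-6-(2-hydroxypropan-2-yl)-3,9-dimethyldeca-2,4,8-trien-1-ol, via Z-vinylsilane 17 (not isolated)
Conditions: (EtO)3SiH (1.2 equiv), [Cp*Ru(MeCN)3]PF6 (3 mol %), CH2Cl2, 0 °C to rt, 1 h; concentrate; CuI (1.0 equiv), Bu4NF (2.2 equiv), THF, rt
Reagents that add atoms: none
Why: Ruthenium-catalysed trans-hydrosilylation followed by copper/fluoride protodesilylation with retention is a net anti addition of H2, so either silane regioisomer gives the E alkene, while the trisubstituted alkenes, the free alcohols and C6 are left alone.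

**Step 9**
Reactants: 19 crocetin dialdehyde, (2E,4E,6E,8E,10E,12E,14E)-2,6,11,15-tetramethylhexadeca-2,4,6,8,10,12,14-heptaenedial
Product: 20 (2E,4E,6E,8E,10E,12E,14E,16E)-2,6,11,15-tetramethyl-17-(4,4,5,5-tetramethyl-1,3,2-dioxaborolan-2-yl)heptadeca-2,4,6,8,10,12,14,16-octaenal
Conditions: 19 (2.0 equiv), Cl2CHBpin (1.0 equiv), CrCl2 (6 equiv), LiI (3 equiv), THF, rt, dark, 8 h; recover 19
Reagents that add atoms: 2-(dichloromethyl)-4,4,5,5-tetramethyl-1,3,2-dioxaborolane, ClC(Cl)B1OC(C)(C)C(C)(C)O1
Why: In this Takai–Utimoto boryl-olefination the gem-dichromium reagent, generated by divalent chromium, adds to an enal carbonyl and eliminates to the E alkenyl boronate, and the limiting reagent against an excess of the symmetric dialdehyde keeps the reaction one-sided.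

**Step 10**
Reactants: 9 (5R)-5-[(2E)-4-hydroxy-3-methylbut-2-en-1-yl]-2,6,6-trimethylcyclohex-1-en-1-yl trifluoromethanesulfonate; 20 octaenal boronate
Product: 21 (all-E,2R)-2-[(2E)-4-hydroxy-3-methylbut-2-en-1-yl]-8'-apo-β-caroten-8'-al
Conditions: Pd(OAc)2 (5 mol %), SPhos (10 mol %), K3PO4 (3 equiv), THF/H2O 10:1, 45 °C, argon, dark
Reagents that add atoms: none
Why: In this Suzuki–Miyaura coupling an electron-rich bulky phosphine on zerovalent palladium inserts into the hindered enol triflate, both alkene geometries are retained, and the aldehyde, the free allylic alcohol and C2 are spectators.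

**Step 11**
Reactants: 18 (2E,4E,6S)-6-(2-hydroxypropan-2-yl)-3,9-dimethyldeca-2,4,8-trien-1-ol; 21 (all-E,2R)-2-[(2E)-4-hydroxy-3-methylbut-2-en-1-yl]-8'-apo-β-caroten-8'-al
Product: 25 CNP0286110.1 = (all-E,2R,2'S)-2-[(2E)-4-hydroxy-3-methylbut-2-en-1-yl]-2'-(3-methylbut-2-en-1-yl)-3',4'-didehydro-1',2'-dihydro-β,ψ-caroten-1'-ol, via phosphonium bromide 22 (not isolated), via phosphorane 23 (not isolated), via 7'Z isomer 24 (not isolated)
Conditions: 18, PPh3·HBr (1.05 equiv), MeOH, 0 °C to rt, 16 h; 21 (0.9 equiv) in CH2Cl2, NaOMe (1.2 equiv), −10 °C to rt, dark; swap to heptane/EtOH, reflux 4 h, crystallise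
Reagents that add atoms: none
Why: In this Wittig olefination the dienylic alcohol ionises under the mild acid and PPh3 takes the primary terminus; the semi-stabilised ylide then joins C7' to C8' as an E/Z mixture, and heating funnels the hindered 7'Z isomer into the crystallising all-E compound, with neither stereocentre next to an acidic position.

## Compound list

| No. | Name | SMILES | Role |
|---|---|---|---|
| 1 | 2,6-dimethylphenol | Cc1cccc(C)c1O | starting material |
| 2 | lithium 2,6-dimethylphenoxide | [Li+].[O-]c1c(C)cccc1C | intermediate |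
| 3 | 2,6,6-trimethylcyclohexa-2,4-dien-1-one | CC1=CC=CC(C)(C)C1=O | intermediate |
| 4 | prenyl pinacolboronate | CC(C)=CCB1OC(C)(C)C(C)(C)O1 | starting material |
| 5 | (5S)-2,6,6-trimethyl-5-(3-methylbut-2-en-1-yl)cyclohex-3-en-1-one (C2 epimers) | O=C1C(C)C=C[C@H](CC=C(C)C)C1(C)C | intermediate |
| 6 | (5S)-2,6,6-trimethyl-5-(3-methylbut-2-en-1-yl)cyclohex-2-en-1-one | O=C1C(C)=CC[C@H](CC=C(C)C)C1(C)C | intermediate |
| 7 | lithium (5R)-2,6,6-trimethyl-5-(3-methylbut-2-en-1-yl)cyclohex-1-en-1-olate | [Li+].[O-]C1=C(C)CC[C@H](CC=C(C)C)C1(C)C | intermediate |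
| 8 | (5R)-2,6,6-trimethyl-5-(3-methylbut-2-en-1-yl)cyclohex-1-en-1-yl triflate | O=S(=O)(OC1=C(C)CC[C@H](CC=C(C)C)C1(C)C)C(F)(F)F | intermediate |
| 9 | (5R)-5-[(2E)-4-hydroxy-3-methylbut-2-en-1-yl]-2,6,6-trimethylcyclohex-1-en-1-yl triflate | O=S(=O)(OC1=C(C)CC[C@H](C/C=C(\C)CO)C1(C)C)C(F)(F)F | intermediate |
| 10 | prenyl bromide | CC(C)=CCBr | starting material |
| 11 | 2-methylprop-1-enylmagnesium bromide | CC(C)=C[Mg]Br | starting material |
| 12 | 2,6-dimethylhepta-2,5-diene | CC(C)=CCC=C(C)C | intermediate |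
| 13 | (3S)-2,2-dimethyl-3-(3-methylbut-2-en-1-yl)oxirane | CC(C)=CC[C@@H]1OC1(C)C | intermediate |
| 14 | (E)-3-methylpent-2-en-4-yn-1-ol | C#C/C(C)=C/CO | starting material |
| 15 | dilithium salt (alkoxide and acetylide) of 14 | [Li+].[Li+].[C-]#C/C(C)=C/C[O-] | intermediate |
| 16 | (2E,6S)-6-(2-hydroxypropan-2-yl)-3,9-dimethyldeca-2,8-dien-4-yn-1-ol | CC(C)=CC[C@@H](C#C/C(C)=C/CO)C(C)(C)O | intermediate |
| 17 | (2E,4Z,6S)-6-(2-hydroxypropan-2-yl)-3,9-dimethyl-4-(triethoxysilyl)deca-2,4,8-trien-1-ol (major regioisomer drawn) | CC(C)=CC[C@@H](/C=C(/C(C)=C/CO)[Si](OCC)(OCC)OCC)C(C)(C)O | intermediate |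
| 18 | (2E,4E,6S)-6-(2-hydroxypropan-2-yl)-3,9-dimethyldeca-2,4,8-trien-1-ol | CC(C)=CC[C@@H](/C=C/C(C)=C/CO)C(C)(C)O | intermediate |
| 19 | crocetin dialdehyde | O=C/C(C)=C/C=C/C(C)=C/C=C/C=C(C)/C=C/C=C(C)/C=O | starting material |
| 20 | all-E 17-(pinacolboryl)-2,6,11,15-tetramethylheptadeca-2,4,6,8,10,12,14,16-octaenal | O=C/C(C)=C/C=C/C(C)=C/C=C/C=C(C)/C=C/C=C(C)/C=C/B1OC(C)(C)C(C)(C)O1 | intermediate |
| 21 | (all-E,2R)-2-[(2E)-4-hydroxy-3-methylbut-2-en-1-yl]-8'-apo-β-caroten-8'-al | O=C/C(C)=C/C=C/C(C)=C/C=C/C=C(C)/C=C/C=C(C)/C=C/C1=C(C)CC[C@H](C/C=C(\C)CO)C1(C)C | intermediate |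
| 22 | [(2E,4E,6S)-6-(2-hydroxypropan-2-yl)-3,9-dimethyldeca-2,4,8-trien-1-yl]triphenylphosphonium bromide | CC(C)=CC[C@@H](/C=C/C(C)=C/C[P+](c1ccccc1)(c1ccccc1)c1ccccc1)C(C)(C)O.[Br-] | intermediate |
| 23 | ylide (phosphorane) of 22 | CC(C)=CC[C@@H](/C=C/C(C)=C/C=P(c1ccccc1)(c1ccccc1)c1ccccc1)C(C)(C)O | intermediate |
| 24 | 7'Z isomer of the target | CC(C)=CC[C@@H](/C=C/C(C)=C/C=C\C(C)=C\C=C\C(C)=C\C=C\C=C(C)\C=C\C=C(C)\C=C\C1=C(C)CC[C@H](C/C=C(\C)CO)C1(C)C)C(C)(C)O | intermediate |
| 25 | CNP0286110.1, (all-E,2R,2'S) | CC(C)=CC[C@@H](/C=C/C(C)=C/C=C/C(C)=C/C=C/C(C)=C/C=C/C=C(C)/C=C/C=C(C)/C=C/C1=C(C)CC[C@H](C/C=C(\C)CO)C1(C)C)C(C)(C)O | target |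

## Step count

- Total steps: 11.
- Longest linear sequence: 6 (steps 1, 2, 3, 4, 10, 11).
- The acyclic branch is 5 steps long (steps 5, 6, 7, 8, 11).

## Steps most likely to fail

**Step 2.** The site of attack (1,6 against 1,4), the end of the prenyl unit that bonds, and the enantioselectivity are all untested on this dienone.
- The fallback sets out from 3 and comes back at 6, at the cost of one extra step.
- It gives up allyl transfer for alkyl transfer, which has close precedent.
- Cu(OTf)2 (2 mol %) with a BINOL-derived phosphoramidite ligand catalyses the 1,6-addition of bis(3-methylbut-3-en-1-yl)zinc (from the Grignard reagent and ZnCl2) to 3 in toluene at −30 °C.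
- This gives (5S)-2,6,6-trimethyl-5-(3-methylbut-3-en-1-yl)cyclohex-3-en-1-one F1, which DBU conjugates to (5S)-2,6,6-trimethyl-5-(3-methylbut-3-en-1-yl)cyclohex-2-en-1-one F2.
- A radical hydrogen-atom-transfer isomerisation then moves the 1,1-disubstituted alkene by one position to the prenyl alkene of 6. It uses chloro[N,N'-bis(3,5-di-tert-butylsalicylidene)-1,2-cyclohexanediaminato]cobalt (3 mol %) and PhSiH3 (5 mol %) in benzene at rt.

**Step 7.** The SN2 attack takes place at an oxirane carbon next to a fully substituted carbon, and the nucleophile is a bulky, aggregated dianion.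
- The fallback sets out from 13 and comes back at 16.
- The smallest possible nucleophile, LiC≡CH·H2NCH2CH2NH2 in DMSO at 25–40 °C, opens 13 to (3S)-3-ethynyl-2,6-dimethylhept-5-en-2-ol F3.
- The enyne is then built at the C4'–C5' bond by Sonogashira coupling of F3 with (E)-3-iodobut-2-en-1-ol (Pd(PPh3)4, CuI, Et3N, rt), which gives 16.

**Step 10.** A tetrasubstituted, doubly flanked enol triflate has to react with a long polyenyl boronate that is prone to protodeboronation.
- The fallback sets out from 9 and 19 and comes back at 21. It reverses the polarity of the coupling.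
- Miyaura borylation of 9 (B2pin2, PdCl2(PPh3)2, PPh3, KOPh, toluene, 50 °C) gives 2-{(5R)-5-[(2E)-4-hydroxy-3-methylbut-2-en-1-yl]-2,6,6-trimethylcyclohex-1-en-1-yl}-4,4,5,5-tetramethyl-1,3,2-dioxaborolane F4.
- One-sided Takai iodo-olefination of excess 19 (CHI3, CrCl2, THF, 0 °C) gives (2E,4E,6E,8E,10E,12E,14E,16E)-17-iodo-2,6,11,15-tetramethylheptadeca-2,4,6,8,10,12,14,16-octaenal F5.
- The fast oxidative addition of the iodide then lets F4 and F5 couple at room temperature (Pd(PPh3)4, aqueous KOH, THF) to give 21.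

## Further compounds

F1 | step 2 | (5S)-2,6,6-trimethyl-5-(3-methylbut-3-en-1-yl)cyclohex-3-en-1-one (C2 epimers) | O=C1C(C)C=C[C@H](CCC(C)=C)C1(C)C
F2 | step 2 | (5S)-2,6,6-trimethyl-5-(3-methylbut-3-en-1-yl)cyclohex-2-en-1-one | O=C1C(C)=CC[C@H](CCC(C)=C)C1(C)C
F3 | step 7 | (3S)-3-ethynyl-2,6-dimethylhept-5-en-2-ol | CC(C)=CC[C@@H](C#C)C(C)(C)O
F4 | step 10 | 2-{(5R)-5-[(2E)-4-hydroxy-3-methylbut-2-en-1-yl]-2,6,6-trimethylcyclohex-1-en-1-yl}-4,4,5,5-tetramethyl-1,3,2-dioxaborolane | CC1(C)OB(OC1(C)C)C2=C(C)CC[C@H](C/C=C(\C)CO)C2(C)C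
F5 | step 10 | (2E,4E,6E,8E,10E,12E,14E,16E)-17-iodo-2,6,11,15-tetramethylheptadeca-2,4,6,8,10,12,14,16-octaenal | O=C/C(C)=C/C=C/C(C)=C/C=C/C=C(C)/C=C/C=C(C)/C=C/I
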